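The route rests on cutting the ring-fusion bond C4a–C8a, the bond shared by the cyclohexane and the tetrahydropyran ring. The ether oxygen on C8a and the hydroxyl on C3 are 1,4-related through C4a and C4, a dissonant pattern that calls for reductive coupling: a SmI2 ketyl–olefin cyclisation of a methyl ketone onto an (E)-enoate closes the cyclohexane 6-exo, sets C4a and C8a and lactonises in the same flask. The precursor is an acyclic keto enoate whose two stereocentres come from a catalytic Michael addition and alkylation on a cyclohexenone template that is then cleaved by ozonolysis. The pyran is closed last by 6-endo opening of a vinyl epoxide.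

Key step: step 8

Remark: locants in the text are those of each compound's own name. C-5 of ketone 9 (lost again in step 5) and the anomeric carbon of lactol 17 are mixtures and are left undefined in the SMILES.

Step 1
Reactants: 1 tert-butyl 2-methylpropanoate
Product: 3 (1-tert-butoxy-2-methylprop-1-enyloxy)trimethylsilane, via lithium ester enolate 2 (not isolated)
Conditions: LiN(i-Pr)2, THF, −78 °C; Me3SiCl, −78 → 20 °C; non-aqueous work-up, distillation
Reagents that add atoms: chlorotrimethylsilane C[Si](C)(C)Cl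
Why: Kinetic ester enolate formation and O-silylation (silyl ketene acetal synthesis) should be clean because the hindered isobutyrate enolate is silylated on oxygen; no stereocentre is formed.

Step 2
Reactants: 4 2-methylcyclohex-2-en-1-one; 3 (1-tert-butoxy-2-methylprop-1-enyloxy)trimethylsilane
Product: 5 tert-butyl 2-methyl-2-[(1S)-2-methyl-3-(trimethylsilyloxy)cyclohex-2-en-1-yl]propanoate
Conditions: oxazaborolidinium triflimide from 3,3-diphenyl-1-(o-tolyl)tetrahydropyrrolo[1,2-c][1,3,2]oxazaborole and Tf2NH (20 mol%; catalyst enantiomer chosen for (S)-5), Ph3PO (25 mol%), toluene, −20 °C; non-aqueous work-up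
Reagents that add atoms: none
Why: Catalytic asymmetric Mukaiyama–Michael addition, in which the chiral boron cation binds the enone carbonyl and shields one face of the β-carbon, so the ketene acetal should add there and pass its silyl group to the enolate oxygen, fixing C-1 as (S) and the enol ether regiochemistry (the proline-derived catalyst is proposed by analogy with cyclohex-2-enone; it is taken in whichever antipode gives the drawn configuration on this α-methyl enone).

Step 3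
Reactants: 5 tert-butyl 2-methyl-2-[(1S)-2-methyl-3-(trimethylsilyloxy)cyclohex-2-en-1-yl]propanoate
Product: 7 tert-butyl 2-[(1R,2S)-2-(1-tert-butoxy-2-methyl-1-oxopropan-2-yl)-1-methyl-6-oxocyclohexyl]acetate, via lithium enolate 6 (not isolated)
Conditions: MeLi, THF, 0 °C; then DMPU, BrCH2CO2t-Bu, −78 → −20 °C
Reagents that add atoms: tert-butyl bromoacetate CC(C)(C)OC(=O)CBr
Why: Regiospecific enolate generation from the silyl enol ether with MeLi and C-alkylation, where the electrophile should enter anti to the bulky neighbouring side chain (held pseudoaxial by A(1,2) strain), giving the quaternary centre with methyl cis and acetate arm trans to that chain.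

Step 4
Reactants: 7 tert-butyl 2-[(1R,2S)-2-(1-tert-butoxy-2-methyl-1-oxopropan-2-yl)-1-methyl-6-oxocyclohexyl]acetate
Product: 9 tert-butyl 2-[(1R,2S)-2-(1-tert-butoxy-2-methyl-1-oxopropan-2-yl)-1,5-dimethyl-6-oxocyclohexyl]acetate (C-5 epimers), via lithium enolate 8 (not isolated)
Conditions: LiN(i-Pr)2, THF, −78 °C; MeI, −78 → 0 °C
Reagents that add atoms: iodomethane CI
Why: Kinetic enolate methylation at the only enolisable ketone α-carbon (the other is quaternary, and the ester CH2 is less acidic); the new centre becomes sp2 in step 5, so its configuration does not matter.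

Step 5
Reactants: 9 tert-butyl 2-[(1R,2S)-2-(1-tert-butoxy-2-methyl-1-oxopropan-2-yl)-1,5-dimethyl-6-oxocyclohexyl]acetate
Product: 11 tert-butyl 2-[(1R,6S)-6-(1-tert-butoxy-2-methyl-1-oxopropan-2-yl)-1,3-dimethyl-2-(trifluoromethylsulfonyloxy)cyclohex-2-en-1-yl]acetate, via potassium enolate 10 (not isolated)
Conditions: KN(SiMe3)2, THF, −78 → 0 °C; PhNTf2, 0 → 20 °C
Reagents that add atoms: N-phenylbis(trifluoromethanesulfonimide) O=S(=O)(N(c1ccccc1)S(=O)(=O)C(F)(F)F)C(F)(F)F
Why: Enol triflate formation, which can give only one regioisomer because the ketone carries a single α-hydrogen.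

Step 6
Reactants: 11 tert-butyl 2-[(1R,6S)-6-(1-tert-butoxy-2-methyl-1-oxopropan-2-yl)-1,3-dimethyl-2-(trifluoromethylsulfonyloxy)cyclohex-2-en-1-yl]acetate
Product: 12 tert-butyl 2-[(1S,6S)-6-(1-tert-butoxy-2-methyl-1-oxopropan-2-yl)-1,3-dimethylcyclohex-2-en-1-yl]acetate
Conditions: Pd(OAc)2 (5 mol%), PPh3, n-Bu3N, HCO2H, DMF, 60 °C
Reagents that add atoms: none
Why: Palladium-catalysed formate reduction of an enol triflate (oxidative addition, formate-to-hydride exchange with loss of CO2, reductive elimination) should leave the trisubstituted ring alkene without touching either stereocentre.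

Step 7
Reactants: 12 tert-butyl 2-[(1S,6S)-6-(1-tert-butoxy-2-methyl-1-oxopropan-2-yl)-1,3-dimethylcyclohex-2-en-1-yl]acetate
Product: 14 7-tert-butyl 1-methyl (2E,4S,5S)-4-(2-tert-butoxy-2-oxoethyl)-4,6,6-trimethyl-5-(3-oxobutyl)hept-2-enedioate, via keto aldehyde 13 (not isolated)
Conditions: O3, CH2Cl2, −78 °C; PPh3, −78 → 20 °C; then Ph3P=CHCO2Me, toluene, 80 °C
Reagents that add atoms: ozone [O-][O+]=O; methyl (triphenylphosphoranylidene)acetate COC(=O)C=P(c1ccccc1)(c1ccccc1)c1ccccc1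
Why: Ozonolysis with reductive work-up followed by a Wittig olefination in the same flask, where the stabilised ylide should react only with the aldehyde (not the methyl ketone) under neutral conditions that avoid aldol closure, giving the (E)-enoate; the aldehyde α-carbon is quaternary, so nothing can epimerise.

Step 8
Reactants: 14 7-tert-butyl 1-methyl (2E,4S,5S)-4-(2-tert-butoxy-2-oxoethyl)-4,6,6-trimethyl-5-(3-oxobutyl)hept-2-enedioate
Product: 16 tert-butyl 2-[(3aS,4R,5S,7aS)-5-(1-tert-butoxy-2-methyl-1-oxopropan-2-yl)-4,7a-dimethyl-2-oxooctahydro-1-benzofuran-4-yl]acetate, via hydroxy ester 15 (not isolated)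
Conditions: SmI2 (2.5 equiv), HMPA, t-BuOH, THF, −78 → 0 °C; then PPTS (cat.), toluene, 50 °C
Reagents that add atoms: none
Why: Electron transfer from SmI2–HMPA to the methyl ketone gives a ketyl radical that adds 6-exo-trig to the β-carbon of the (E)-enoate; a second electron transfer and protonation by t-BuOH give the trivalent samarium alkoxide of hydroxy ester 15, which closes the γ-lactone by 5-exo-trig acyl substitution (completed with PPTS). The closest known reaction is the Molander ketyl–olefin cyclisation of ketones tethered to α,β-unsaturated esters. The cyclohexane should close through a chair in which the tert-alkyl side chain at C-5 is equatorial, which places the methyl of the quaternary C-4 axial and its acetate arm equatorial. The enoate takes the equatorial position at the forming C-3a and the bulky, HMPA-solvated O–Sm group of the ketyl lies anti to it, so hydroxyl and CH2CO2Me end up trans-diequatorial with the new methyl axial; C-7a (S) and C-3a (S) are thus set by the two existing centres. The step needs ketyl chemistry in the presence of three esters and anti rather than chelated syn addition; the slow reduction of tert-butyl esters and the non-chelating HMPA medium should secure both.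

Step 9
Reactants: 16 tert-butyl 2-[(3aS,4R,5S,7aS)-5-(1-tert-butoxy-2-methyl-1-oxopropan-2-yl)-4,7a-dimethyl-2-oxooctahydro-1-benzofuran-4-yl]acetate
Product: 17 tert-butyl 2-[(3aS,4R,5S,7aS)-5-(1-tert-butoxy-2-methyl-1-oxopropan-2-yl)-2-hydroxy-4,7a-dimethyloctahydro-1-benzofuran-4-yl]acetate (anomers)
Conditions: i-Bu2AlH (1.1 equiv), CH2Cl2, −78 °C; aq. KNaC4H4O6
Reagents that add atoms: none
Why: Partial reduction of a γ-lactone to the lactol, which should stop at the aluminium hemiacetal at −78 °C while the two hindered tert-butyl esters are not attacked.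

Step 10
Reactants: 17 tert-butyl 2-[(3aS,4R,5S,7aS)-5-(1-tert-butoxy-2-methyl-1-oxopropan-2-yl)-2-hydroxy-4,7a-dimethyloctahydro-1-benzofuran-4-yl]acetate
Product: 18 tert-butyl 2-[(1R,2S,3S,6S)-6-(1-tert-butoxy-2-methyl-1-oxopropan-2-yl)-3-hydroxy-2-[(2Z)-3-iodobut-2-en-1-yl]-1,3-dimethylcyclohexyl]acetate
Conditions: EtPPh3I, n-BuLi, THF, 20 °C; I2, −78 °C; NaN(SiMe3)2, −78 → −20 °C; then 17 (pre-treated with NaN(SiMe3)2), −78 → −20 °C
Reagents that add atoms: ethyltriphenylphosphonium iodide CC[P+](c1ccccc1)(c1ccccc1)c1ccccc1.[I-]; iodine II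
Why: Stork–Zhao-type Wittig olefination with the α-iodo ylide on the open hydroxy-aldehyde form of the lactol, which under kinetic conditions should give the (Z)-iodoalkene with iodine cis to the chain.

Step 11
Reactants: 18 tert-butyl 2-[(1R,2S,3S,6S)-6-(1-tert-butoxy-2-methyl-1-oxopropan-2-yl)-3-hydroxy-2-[(2Z)-3-iodobut-2-en-1-yl]-1,3-dimethylcyclohexyl]acetate
Product: 19 tert-butyl 2-[(1R,2S,3S,6S)-6-(1-tert-butoxy-2-methyl-1-oxopropan-2-yl)-3-hydroxy-1,3-dimethyl-2-[(2Z)-3-methylpenta-2,4-dien-1-yl]cyclohexyl]acetate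
Conditions: CH2=CHSnBu3, Pd(PPh3)4 (5 mol%), CuI (10 mol%), DMF, 40 °C
Reagents that add atoms: tributyl(vinyl)stannane C=C[Sn](CCCC)(CCCC)CCCC
Why: Stille cross-coupling proceeds with retention of alkene geometry, so the vinyl group should replace iodine cis to the chain and give the (Z)-1,3-diene; the free tertiary alcohol is tolerated.

Step 12
Reactants: 19 tert-butyl 2-[(1R,2S,3S,6S)-6-(1-tert-butoxy-2-methyl-1-oxopropan-2-yl)-3-hydroxy-1,3-dimethyl-2-[(2Z)-3-methylpenta-2,4-dien-1-yl]cyclohexyl]acetate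
Product: 21 tert-butyl 2-[(2S,3S,4aS,5R,6S,8aS)-5-(2-tert-butoxy-2-oxoethyl)-2-ethenyl-3-hydroxy-2,5,8a-trimethyloctahydro-2H-chromen-6-yl]-2-methylpropanoate, via vinyl epoxide 20 (not isolated)
Conditions: L-fructose-derived Shi ketone (1,2:4,5-di-O-isopropylidene-β-L-erythro-2,3-hexodiulo-2,6-pyranose, 30 mol%), KHSO5 (as Oxone, 2KHSO5·KHSO4·K2SO4), K2CO3, Bu4NHSO4, MeCN–CH2(OMe)2–aq. Na2B4O7 buffer, 0 °C; then CSA (10 mol%), CH2Cl2, −40 → 0 °C
Reagents that add atoms: potassium peroxymonosulfate [K+].[O-]S(=O)(=O)OO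
Why: Shi asymmetric epoxidation (chiral dioxirane, spiro transition state) should oxidise the electron-rich trisubstituted alkene of the diene on the face giving the (2S,3R)-oxirane, and acid then triggers a vinyl-directed 6-endo-tet hydroxy-epoxide opening by the tertiary hydroxyl at the tertiary allylic carbon with inversion, so C-2 (S) and C-3 (S) follow from the (Z)-geometry and the reagent-controlled epoxide face.

Step 13
Reactants: 21 tert-butyl 2-[(2S,3S,4aS,5R,6S,8aS)-5-(2-tert-butoxy-2-oxoethyl)-2-ethenyl-3-hydroxy-2,5,8a-trimethyloctahydro-2H-chromen-6-yl]-2-methylpropanoate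
Product: 22 2-[(2S,3S,4aS,5R,6S,8aS)-5-(carboxymethyl)-2-ethenyl-3-hydroxy-2,5,8a-trimethyloctahydro-2H-chromen-6-yl]-2-methylpropanoic acid
Conditions: CF3CO2H–CH2Cl2 (1:4), 0 °C; evaporation; brief K2CO3, MeOH–H2O; acidification to pH 3
Reagents that add atoms: none
Why: Acidolysis of both tert-butyl esters (E1 loss of isobutene) should leave the tertiary allylic ether intact at 0 °C because the adjacent hydroxyl disfavours its ionisation, and the mild basic work-up removes any trifluoroacetate formed on the alcohol.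

Compound list
1 | tert-butyl 2-methylpropanoate | CC(C)C(=O)OC(C)(C)C | starting material
2 | lithium 1-tert-butoxy-2-methylprop-1-en-1-olate | [Li+].CC(C)=C([O-])OC(C)(C)C | intermediate
3 | (1-tert-butoxy-2-methylprop-1-enyloxy)trimethylsilane | CC(C)=C(OC(C)(C)C)O[Si](C)(C)C | intermediate
4 | 2-methylcyclohex-2-en-1-one | CC1=CCCCC1=O | starting material
5 | tert-butyl 2-methyl-2-[(1S)-2-methyl-3-(trimethylsilyloxy)cyclohex-2-en-1-yl]propanoate | C[Si](C)(C)OC1=C(C)[C@@H](C(C)(C)C(=O)OC(C)(C)C)CCC1 | intermediate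
6 | lithium (3S)-3-(1-tert-butoxy-2-methyl-1-oxopropan-2-yl)-2-methylcyclohex-1-en-1-olate | [Li+].[O-]C1=C(C)[C@@H](C(C)(C)C(=O)OC(C)(C)C)CCC1 | intermediate
7 | tert-butyl 2-[(1R,2S)-2-(1-tert-butoxy-2-methyl-1-oxopropan-2-yl)-1-methyl-6-oxocyclohexyl]acetate | O=C1CCC[C@H](C(C)(C)C(=O)OC(C)(C)C)[C@@]1(C)CC(=O)OC(C)(C)C | intermediate
8 | lithium (5S,6R)-5-(1-tert-butoxy-2-methyl-1-oxopropan-2-yl)-6-(2-tert-butoxy-2-oxoethyl)-6-methylcyclohex-1-en-1-olate | [Li+].[O-]C1=CCC[C@H](C(C)(C)C(=O)OC(C)(C)C)[C@@]1(C)CC(=O)OC(C)(C)C | intermediate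
9 | tert-butyl 2-[(1R,2S)-2-(1-tert-butoxy-2-methyl-1-oxopropan-2-yl)-1,5-dimethyl-6-oxocyclohexyl]acetate (C-5 epimers) | O=C1C(C)CC[C@H](C(C)(C)C(=O)OC(C)(C)C)[C@@]1(C)CC(=O)OC(C)(C)C | intermediate
10 | potassium (5S,6R)-5-(1-tert-butoxy-2-methyl-1-oxopropan-2-yl)-6-(2-tert-butoxy-2-oxoethyl)-2,6-dimethylcyclohex-1-en-1-olate | [K+].[O-]C1=C(C)CC[C@H](C(C)(C)C(=O)OC(C)(C)C)[C@@]1(C)CC(=O)OC(C)(C)C | intermediate
11 | tert-butyl 2-[(1R,6S)-6-(1-tert-butoxy-2-methyl-1-oxopropan-2-yl)-1,3-dimethyl-2-(trifluoromethylsulfonyloxy)cyclohex-2-en-1-yl]acetate | O=S(=O)(OC1=C(C)CC[C@H](C(C)(C)C(=O)OC(C)(C)C)[C@@]1(C)CC(=O)OC(C)(C)C)C(F)(F)F | intermediate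
12 | tert-butyl 2-[(1S,6S)-6-(1-tert-butoxy-2-methyl-1-oxopropan-2-yl)-1,3-dimethylcyclohex-2-en-1-yl]acetate | CC1=C[C@](C)(CC(=O)OC(C)(C)C)[C@@H](C(C)(C)C(=O)OC(C)(C)C)CC1 | intermediate
13 | di-tert-butyl (3S,4R)-4-formyl-2,2,4-trimethyl-3-(3-oxobutyl)hexanedioate | CC(=O)CC[C@H](C(C)(C)C(=O)OC(C)(C)C)[C@@](C)(CC(=O)OC(C)(C)C)C=O | intermediate
14 | 7-tert-butyl 1-methyl (2E,4S,5S)-4-(2-tert-butoxy-2-oxoethyl)-4,6,6-trimethyl-5-(3-oxobutyl)hept-2-enedioate | CC(=O)CC[C@H](C(C)(C)C(=O)OC(C)(C)C)[C@@](C)(CC(=O)OC(C)(C)C)/C=C/C(=O)OC | intermediate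
15 | tert-butyl 2-[(1R,2S,3S,6S)-6-(1-tert-butoxy-2-methyl-1-oxopropan-2-yl)-3-hydroxy-2-(2-methoxy-2-oxoethyl)-1,3-dimethylcyclohexyl]acetate | C[C@]1(O)CC[C@H](C(C)(C)C(=O)OC(C)(C)C)[C@@](C)(CC(=O)OC(C)(C)C)[C@@H]1CC(=O)OC | intermediate
16 | tert-butyl 2-[(3aS,4R,5S,7aS)-5-(1-tert-butoxy-2-methyl-1-oxopropan-2-yl)-4,7a-dimethyl-2-oxooctahydro-1-benzofuran-4-yl]acetate (trans-fused γ-lactone) | C[C@]12CC[C@H](C(C)(C)C(=O)OC(C)(C)C)[C@@](C)(CC(=O)OC(C)(C)C)[C@@H]1CC(=O)O2 | intermediate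
17 | tert-butyl 2-[(3aS,4R,5S,7aS)-5-(1-tert-butoxy-2-methyl-1-oxopropan-2-yl)-2-hydroxy-4,7a-dimethyloctahydro-1-benzofuran-4-yl]acetate (anomers) | C[C@]12CC[C@H](C(C)(C)C(=O)OC(C)(C)C)[C@@](C)(CC(=O)OC(C)(C)C)[C@@H]1CC(O)O2 | intermediate
18 | tert-butyl 2-[(1R,2S,3S,6S)-6-(1-tert-butoxy-2-methyl-1-oxopropan-2-yl)-3-hydroxy-2-[(2Z)-3-iodobut-2-en-1-yl]-1,3-dimethylcyclohexyl]acetate | C[C@]1(O)CC[C@H](C(C)(C)C(=O)OC(C)(C)C)[C@@](C)(CC(=O)OC(C)(C)C)[C@@H]1C/C=C(/C)I | intermediate
19 | tert-butyl 2-[(1R,2S,3S,6S)-6-(1-tert-butoxy-2-methyl-1-oxopropan-2-yl)-3-hydroxy-1,3-dimethyl-2-[(2Z)-3-methylpenta-2,4-dien-1-yl]cyclohexyl]acetate | C[C@]1(O)CC[C@H](C(C)(C)C(=O)OC(C)(C)C)[C@@](C)(CC(=O)OC(C)(C)C)[C@@H]1C/C=C(/C)C=C | intermediate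
20 | tert-butyl 2-[(1R,2S,3S,6S)-6-(1-tert-butoxy-2-methyl-1-oxopropan-2-yl)-2-{[(2S,3R)-3-ethenyl-3-methyloxiran-2-yl]methyl}-3-hydroxy-1,3-dimethylcyclohexyl]acetate | C[C@]1(O)CC[C@H](C(C)(C)C(=O)OC(C)(C)C)[C@@](C)(CC(=O)OC(C)(C)C)[C@@H]1C[C@@H]2O[C@]2(C)C=C | intermediate
21 | tert-butyl 2-[(2S,3S,4aS,5R,6S,8aS)-5-(2-tert-butoxy-2-oxoethyl)-2-ethenyl-3-hydroxy-2,5,8a-trimethyloctahydro-2H-chromen-6-yl]-2-methylpropanoate | C=C[C@]1(C)O[C@@]2(C)CC[C@H](C(C)(C)C(=O)OC(C)(C)C)[C@@](C)(CC(=O)OC(C)(C)C)[C@@H]2C[C@@H]1O | intermediate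
22 | 2-[(2S,3S,4aS,5R,6S,8aS)-5-(carboxymethyl)-2-ethenyl-3-hydroxy-2,5,8a-trimethyloctahydro-2H-chromen-6-yl]-2-methylpropanoic acid | C=C[C@]1(C)O[C@@]2(C)CC[C@H](C(C)(C)C(=O)O)[C@@](C)(CC(=O)O)[C@@H]2C[C@@H]1O | target

Total step count: 13. Longest linear sequence: 13 steps (1 to 22; enone 4 enters at step 2).

Steps most likely to fail

Step 2. The α-methyl group may weaken the organised binding of the enone to the chiral boron cation, so that the rate and the facial discrimination at the β-carbon both drop. The fallback replaces asymmetric catalysis by a racemic three-component coupling and resolution. It sets out from 1 and 4: the lithium enolate 2 is added to 4 in THF at −78 °C (conjugate addition of the hindered ester enolate), which gives enolate 6 together with its mirror image, lithium (3R)-3-(1-tert-butoxy-2-methyl-1-oxopropan-2-yl)-2-methylcyclohex-1-en-1-olate F1. Alkylation in the same flask with tert-butyl bromoacetate gives racemic ketone, which is resolved by preparative chromatography on a chiral stationary phase. The unwanted enantiomer, tert-butyl 2-[(1S,2R)-2-(1-tert-butoxy-2-methyl-1-oxopropan-2-yl)-1-methyl-6-oxocyclohexyl]acetate F2, is set aside and the route is rejoined at 7.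

Step 8. The ketyl may be reduced further or protonated before the slow 6-exo closure next to the quaternary carbon, or it may close with the oxygen axial, which would erode selectivity at the carbinol carbon. The fallback forms the same bond by hydrogen-atom-transfer radical chemistry. It sets out from 14: kinetic enolisation of the methyl ketone (LiN(i-Pr)2, t-BuMe2SiCl, THF–DMPU, −78 °C) gives the silyl enol ether 7-tert-butyl 1-methyl (2E,4S,5S)-4-(2-tert-butoxy-2-oxoethyl)-5-[3-(tert-butyldimethylsilyloxy)but-3-en-1-yl]-4,6,6-trimethylhept-2-enedioate F3. Fe(acac)3 and PhSiH3 in EtOH at 60 °C transfer a hydrogen atom to the enol ether; the resulting α-silyloxy radical adds 6-exo to the enoate to give tert-butyl 2-[(1R,2S,3S,6S)-6-(1-tert-butoxy-2-methyl-1-oxopropan-2-yl)-3-(tert-butyldimethylsilyloxy)-2-(2-methoxy-2-oxoethyl)-1,3-dimethylcyclohexyl]acetate F4. Bu4NF in THF removes the silyl group and the alkoxide lactonises, which rejoins the route at 16.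

Step 10. The lactol may open too slowly at the low temperature that the thermally labile iodo ylide requires, so that the ylide decomposes before olefination and geometric purity suffers. The fallback builds the (Z)-alkene with a phosphonate and then elaborates the ester to the vinyl group. It sets out from 17: Still–Gennari olefination (methyl 2-[bis(2,2,2-trifluoroethoxy)phosphoryl]propanoate, KN(SiMe3)2, 18-crown-6, THF, −78 °C) gives tert-butyl 2-[(1R,2S,3S,6S)-6-(1-tert-butoxy-2-methyl-1-oxopropan-2-yl)-3-hydroxy-2-[(2Z)-4-methoxy-3-methyl-4-oxobut-2-en-1-yl]-1,3-dimethylcyclohexyl]acetate F5. Reduction with i-Bu2AlH at −78 °C gives tert-butyl 2-[(1R,2S,3S,6S)-6-(1-tert-butoxy-2-methyl-1-oxopropan-2-yl)-3-hydroxy-2-[(2Z)-4-hydroxy-3-methylbut-2-en-1-yl]-1,3-dimethylcyclohexyl]acetate F6. Oxidation with MnO2 in CH2Cl2 gives tert-butyl 2-[(1R,2S,3S,6S)-6-(1-tert-butoxy-2-methyl-1-oxopropan-2-yl)-3-hydroxy-1,3-dimethyl-2-[(2Z)-3-methyl-4-oxobut-2-en-1-yl]cyclohexyl]acetate F7, and methylenation with Ph3P=CH2 rejoins the route at 19.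

Further compounds
F1 | step 2 | lithium (3R)-3-(1-tert-butoxy-2-methyl-1-oxopropan-2-yl)-2-methylcyclohex-1-en-1-olate | [Li+].[O-]C1=C(C)[C@H](C(C)(C)C(=O)OC(C)(C)C)CCC1
F2 | step 2 | tert-butyl 2-[(1S,2R)-2-(1-tert-butoxy-2-methyl-1-oxopropan-2-yl)-1-methyl-6-oxocyclohexyl]acetate | O=C1CCC[C@@H](C(C)(C)C(=O)OC(C)(C)C)[C@]1(C)CC(=O)OC(C)(C)C
F3 | step 8 | 7-tert-butyl 1-methyl (2E,4S,5S)-4-(2-tert-butoxy-2-oxoethyl)-5-[3-(tert-butyldimethylsilyloxy)but-3-en-1-yl]-4,6,6-trimethylhept-2-enedioate | C=C(O[Si](C)(C)C(C)(C)C)CC[C@H](C(C)(C)C(=O)OC(C)(C)C)[C@@](C)(CC(=O)OC(C)(C)C)/C=C/C(=O)OC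
F4 | step 8 | tert-butyl 2-[(1R,2S,3S,6S)-6-(1-tert-butoxy-2-methyl-1-oxopropan-2-yl)-3-(tert-butyldimethylsilyloxy)-2-(2-methoxy-2-oxoethyl)-1,3-dimethylcyclohexyl]acetate | C[C@]1(O[Si](C)(C)C(C)(C)C)CC[C@H](C(C)(C)C(=O)OC(C)(C)C)[C@@](C)(CC(=O)OC(C)(C)C)[C@@H]1CC(=O)OC
F5 | step 10 | tert-butyl 2-[(1R,2S,3S,6S)-6-(1-tert-butoxy-2-methyl-1-oxopropan-2-yl)-3-hydroxy-2-[(2Z)-4-methoxy-3-methyl-4-oxobut-2-en-1-yl]-1,3-dimethylcyclohexyl]acetate | C[C@]1(O)CC[C@H](C(C)(C)C(=O)OC(C)(C)C)[C@@](C)(CC(=O)OC(C)(C)C)[C@@H]1C/C=C(/C)C(=O)OC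
F6 | step 10 | tert-butyl 2-[(1R,2S,3S,6S)-6-(1-tert-butoxy-2-methyl-1-oxopropan-2-yl)-3-hydroxy-2-[(2Z)-4-hydroxy-3-methylbut-2-en-1-yl]-1,3-dimethylcyclohexyl]acetate | C[C@]1(O)CC[C@H](C(C)(C)C(=O)OC(C)(C)C)[C@@](C)(CC(=O)OC(C)(C)C)[C@@H]1C/C=C(/C)CO
F7 | step 10 | tert-butyl 2-[(1R,2S,3S,6S)-6-(1-tert-butoxy-2-methyl-1-oxopropan-2-yl)-3-hydroxy-1,3-dimethyl-2-[(2Z)-3-methyl-4-oxobut-2-en-1-yl]cyclohexyl]acetate | C[C@]1(O)CC[C@H](C(C)(C)C(=O)OC(C)(C)C)[C@@](C)(CC(=O)OC(C)(C)C)[C@@H]1C/C=C(/C)C=O
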